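## Retrosynthetic overview

1. Target ⇐ deconjugative α‑protonation of the Δ8(9) enal‑ester ⇐ Pd formylation of the enol triflate of a C9‑keto/C8‑ester. The side chain comes from cross‑metathesis of a C4 allyl group.
2. C3–Cl ⇐ C3 alcohol (from the ketone) by radical deoxychlorination. C1–OH ⇐ 1α‑selective conjugate borylation of the Δ1‑en‑3‑one.
3. The C4 quaternary centre and the trans ring fusion ⇐ reductive allylation of a 4‑methyl octalone.
4. Ring B, including its ester carbon ⇐ one‑carbon ring expansion of the cyclopentanone of a Hajos–Parrish‑type enedione with methyl diazoacetate (key step).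
5. Ring order: purchased five‑membered dione ring → ring A by Michael addition and asymmetric aldol → five‑membered ring enlarged to ring B.

**Assumption:** methyl diazoacetate is bought as a commercial solution.

**Locants:** drimane type. Ring A = C1–C5 and C10. Ring B = C5–C10. C11 = formyl carbon, C12 = ester carbon. β is the face of the C10 methyl group.

## Route

Step 1
Reactants: 1 2‑methylcyclopentane‑1,3‑dione; 2 pent‑1‑en‑3‑one
Product: 3 2‑methyl‑2‑(3‑oxopentyl)cyclopentane‑1,3‑dione
Conditions: H2O, AcOH (cat.), 75 °C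
Reagents that add atoms: none
Why: Michael addition of the acidic 2‑alkyl‑1,3‑dione to the vinyl ketone, which creates no stereocentre.

Step 2
Reactants: 3 triketone
Product: 4 (7aS)‑4,7a‑dimethyl‑2,3,7,7a‑tetrahydro‑1H‑indene‑1,5(6H)‑dione
Conditions: (S)‑phenylalanine, (1S)‑(+)‑CSA, DMF, 30→70 °C; recrystallise
Reagents that add atoms: none
Why: Hajos–Parrish–Eder–Sauer–Wiechert enamine aldol condensation, in which the (S)‑amino acid distinguishes the enantiotopic ring ketones and sets C10 (S, β‑methyl).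

Step 3
Reactants: 4 enedione; 5 methyl diazoacetate
Product: 6 methyl (8aS)‑5,8a‑dimethyl‑1,6‑dioxo‑1,2,3,4,6,7,8,8a‑octahydronaphthalene‑2‑carboxylate (C8 epimers/enol)
Conditions: BF3·OEt2, CH2Cl2, 0 °C→rt
Reagents that add atoms: none
Why: Lewis‑acid diazoacetate homologation (Büchner–Curtius–Schlotterbeck ring expansion), in which the diazo carbon adds to the saturated ketone rather than the deactivated enone and the less substituted CH2 undergoes the 1,2‑shift with loss of N2, giving ring B with C9=O and C8–CO2Me while C10 is untouched.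

Step 4
Reactants: 6 octalone β‑keto ester; 7 allyl bromide
Product: 9 methyl 4α‑allyl‑4β,10β‑dimethyl‑3,9‑dioxo‑5α‑H‑trans‑decalin‑8‑carboxylate, via dilithium bis‑enolate 8 (not isolated)
Conditions: LiHMDS, THF; Li, NH3(l), t‑BuOH (1 equiv), −78 °C; 7 (1.05 equiv); NH4Cl
Reagents that add atoms: none
Why: Stork reductive alkylation, in which the pre‑formed β‑keto ester enolate resists reduction, axial protonation at C5 gives the trans fusion, and the more reactive C3/C4 enolate is allylated anti to the C10 methyl (4α‑allyl, 4β‑Me).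

Step 5
Reactants: 9 diketo ester
Product: 10 Δ8(9) enol triflate of 9 (C9–OTf, C8–CO2Me, C3 ketone kept)
Conditions: Tf2O, i‑Pr2NEt, CH2Cl2, −78 °C
Reagents that add atoms: triflic anhydride O=S(=O)(OS(=O)(=O)C(F)(F)F)C(F)(F)F
Why: O‑triflation of the enolised β‑keto ester, since only this acidic site is deprotonated by the amine.

Step 6
Reactants: 10 enol triflate
Product: 11 Δ1‑en‑3‑one of 10
Conditions: IBX, DMSO/PhF, 75 °C
Reagents that add atoms: none
Why: IBX dehydrogenation, regiodefined because the C3 ketone can enolise only towards C2 (C4 is quaternary).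

Step 7
Reactants: 11 Δ1‑enone
Product: 12 1α‑(pinacolboryl)‑3‑ketone
Conditions: CuCl/DPEphos (5 mol %), NaOt‑Bu (10 mol %), B2pin2, MeOH, THF, rt
Reagents that add atoms: bis(pinacolato)diboron CC1(C)OB(OC1(C)C)B1OC(C)(C)C(C)(C)O1
Why: Cu‑catalysed conjugate borylation, in which Cu–Bpin attacks C1 axially from the α face, anti to the C10 methyl, and sets C1, while the hindered tetrasubstituted triflyloxy enoate does not react.

Step 8
Reactants: 12 β‑boryl ketone
Product: 13 C3 alcohol (drawn 3β; both epimers are used)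
Conditions: NaBH4, MeOH/CH2Cl2, −20 °C
Reagents that add atoms: none
Why: chemoselective hydride reduction of the only ketone, whose C3 configuration is erased in step 9.

Step 9
Reactants: 13 C3 alcohol
Product: 15 3β‑chloro‑1α‑(pinacolboryl) enol triflate, via benzoxazoline alcohol adduct 14 (not isolated)
Conditions: 5,7‑di‑tert‑butyl‑3‑phenylbenzoxazolium BF4, pyridine, MTBE, rt; then [Ir(ppy)2(dtbbpy)]PF6 (1 mol %), quinuclidine (20 mol %), Cl3CCO2Et, MTBE/DMA, 450 nm, rt
Reagents that add atoms: ethyl trichloroacetate CCOC(=O)C(Cl)(Cl)Cl (Cl of 15); 5,7‑di‑tert‑butyl‑3‑phenylbenzoxazol‑3‑ium tetrafluoroborate CC(C)(C)c1cc2c(OC=[N+]2c2ccccc2)c(c1)C(C)(C)C.F[B-](F)(F)F (atoms of 14 only)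
Why: Proposed new method: the hindered alcohol adds to the benzoxazolium C2, excited Ir(III) oxidises the adduct nitrogen, and loss of the C2 proton followed by β‑scission releases the C3 radical with no cation, so no Wagner–Meerwein shift next to C4 can occur; this radical abstracts Cl from Cl3CCO2Et, and the •CCl2CO2Et formed is reduced by Ir(II) and protonated, which makes the cycle redox neutral; Cl is delivered to the β (equatorial) side because the α face is blocked by the axial 1α‑Bpin and 5α‑H, which sets C3; the closest known reaction types are photoredox deoxygenative C–C coupling of such alcohol adducts and radical deoxychlorination of oxalates with trichloroacetate.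

Step 10
Reactants: 15 chloride; 16 2‑methylbut‑3‑en‑2‑ol
Product: 17 (E)‑4‑hydroxy‑4‑methylpent‑2‑enyl side‑chain compound
Conditions: Hoveyda–Grubbs II (5 mol %), 16 (5 equiv), CH2Cl2, 40 °C
Reagents that add atoms: none
Why: olefin cross‑metathesis of the terminal allyl group with a hindered tertiary allylic alcohol partner is E‑selective, and the tetrasubstituted enoate is inert.

Step 11
Reactants: 17 enol triflate
Product: 18 Δ8(9) 9‑formyl‑8‑carboxylate (enal‑ester), with 1α‑Bpin retained
Conditions: Pd(OAc)2/dppp (5 mol %), CO (1 atm), Et3SiH, Et3N, DMF, 60 °C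
Reagents that add atoms: carbon monoxide [C-]#[O+]
Why: Pd‑catalysed reductive carbonylation (formylation) of a vinyl triflate, run with C1 still as Bpin so that no hydroxyl can trap the acyl‑palladium as a lactone.

Step 12
Reactants: 18 boryl enal
Product: 19 1α‑hydroxy Δ8(9) enal‑ester
Conditions: Me3NO, THF, 60 °C; aqueous work‑up
Reagents that add atoms: trimethylamine N‑oxide C[N+](C)(C)[O-]
Why: amine‑oxide oxidation of the C–B bond (1,2‑metallate shift with retention) gives the 1α‑OH without a nucleophilic peroxide that could attack the electron‑poor alkene.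

Step 13
Reactants: 19 conjugated enal
Product: 21 target, methyl (1R,4aR,5S,6S,8S,8aS)‑6‑chloro‑1‑formyl‑8‑hydroxy‑5‑[(E)‑4‑hydroxy‑4‑methylpent‑2‑enyl]‑5,8a‑dimethyl‑1,4,4a,5,6,7,8,8a‑octahydronaphthalene‑2‑carboxylate, via tripotassium dienolate 20 (not isolated)
Conditions: KHMDS (3.3 equiv), THF, −78 °C; AcOH, −78 °C
Reagents that add atoms: none
Why: deconjugative kinetic protonation, in which γ‑deprotonation at C7 gives the extended dienolate and α‑protonation at C9 from the open α face (anti to the C10 methyl, on the side of the 1α‑oxygen) gives 9α‑H/9β‑CHO with the alkene left at Δ7 in conjugation with the ester.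

## Compound list

1 | 2‑methylcyclopentane‑1,3‑dione | CC1C(=O)CCC1=O | starting material
2 | pent‑1‑en‑3‑one | CCC(=O)C=C | starting material
3 | 2‑methyl‑2‑(3‑oxopentyl)cyclopentane‑1,3‑dione | CCC(=O)CCC1(C)C(=O)CCC1=O | intermediate
4 | (7aS)‑4,7a‑dimethyl hydrindenedione | O=C1CCC2=C(C)C(=O)CC[C@]12C | intermediate
5 | methyl diazoacetate | COC(=O)C=[N+]=[N-] | starting material
6 | ring‑expanded octalone β‑keto ester | COC(=O)C1CCC2=C(C)C(=O)CC[C@]2(C)C1=O | intermediate
7 | allyl bromide | C=CCBr | starting material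
8 | dilithium bis‑enolate | COC(=O)C=1CC[C@H]2C(C)=C([O-])CC[C@]2(C)C=1[O-].[Li+].[Li+] | intermediate
9 | 4α‑allyl trans‑decalin diketo ester | COC(=O)C1CC[C@H]2[C@](C)(CC=C)C(=O)CC[C@]2(C)C1=O | intermediate
10 | Δ8(9) enol triflate | COC(=O)C=1CC[C@H]2[C@](C)(CC=C)C(=O)CC[C@]2(C)C=1OS(=O)(=O)C(F)(F)F | intermediate
11 | Δ1‑en‑3‑one | COC(=O)C=1CC[C@H]2[C@](C)(CC=C)C(=O)C=C[C@]2(C)C=1OS(=O)(=O)C(F)(F)F | intermediate
12 | 1α‑Bpin 3‑ketone | COC(=O)C=1CC[C@H]2[C@](C)(CC=C)C(=O)C[C@H](B3OC(C)(C)C(C)(C)O3)[C@]2(C)C=1OS(=O)(=O)C(F)(F)F | intermediate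
13 | C3 alcohol | COC(=O)C=1CC[C@H]2[C@](C)(CC=C)[C@@H](O)C[C@H](B3OC(C)(C)C(C)(C)O3)[C@]2(C)C=1OS(=O)(=O)C(F)(F)F | intermediate
14 | benzoxazoline alcohol adduct | COC(=O)C=1CC[C@H]2[C@](C)(CC=C)[C@@H](OC3Oc4c(N3c3ccccc3)cc(C(C)(C)C)cc4C(C)(C)C)C[C@H](B3OC(C)(C)C(C)(C)O3)[C@]2(C)C=1OS(=O)(=O)C(F)(F)F | intermediate
15 | 3β‑chloride | COC(=O)C=1CC[C@H]2[C@](C)(CC=C)[C@@H](Cl)C[C@H](B3OC(C)(C)C(C)(C)O3)[C@]2(C)C=1OS(=O)(=O)C(F)(F)F | intermediate
16 | 2‑methylbut‑3‑en‑2‑ol | CC(C)(O)C=C | starting material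
17 | cross‑metathesis product | COC(=O)C=1CC[C@H]2[C@](C)(C/C=C/C(C)(C)O)[C@@H](Cl)C[C@H](B3OC(C)(C)C(C)(C)O3)[C@]2(C)C=1OS(=O)(=O)C(F)(F)F | intermediate
18 | boryl enal‑ester | COC(=O)C=1CC[C@H]2[C@](C)(C/C=C/C(C)(C)O)[C@@H](Cl)C[C@H](B3OC(C)(C)C(C)(C)O3)[C@]2(C)C=1C=O | intermediate
19 | 1α‑hydroxy enal‑ester | COC(=O)C=1CC[C@H]2[C@](C)(C/C=C/C(C)(C)O)[C@@H](Cl)C[C@H](O)[C@]2(C)C=1C=O | intermediate
20 | tripotassium dienolate | COC(=O)C1=CC[C@H]2[C@](C)(C/C=C/C(C)(C)[O-])[C@@H](Cl)C[C@H]([O-])[C@]2(C)C1=C[O-].[K+].[K+].[K+] | intermediate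
21 | CNP0167913.1 | COC(=O)C1=CC[C@H]2[C@](C)(C/C=C/C(C)(C)O)[C@@H](Cl)C[C@H](O)[C@]2(C)[C@H]1C=O | target

## Step count and risks

Total step count: 13. Longest linear sequence: 13.

**Step 9 (new deoxychlorination).** The risks are poor adduct formation at the neopentyl alcohol and a low β:α ratio in the Cl transfer.
- The fallback sets out from 13 and comes back at 15, using known chemistry.
- Acylation of 13 with methyl chlorooxoacetate gives the mixed methyl oxalate F3.
- One equivalent of CsOH gives the cesium oxalate F4.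
- Ir photoredox oxidation of F4 in the presence of ethyl trichloroacetate (radical deoxychlorination of oxalates) gives 15.

**Step 4 (reductive allylation with a free β‑keto ester).** The risks are over‑reduction and allylation at C8.
- The fallback sets out from 6 and comes back at 9, and avoids dissolving metal.
- HAT conjugate reduction of 6 (Mn(dpm)3, PhSiH3, i‑PrOH) gives the trans‑fused saturated 4α‑methyl diketo ester F1.
- TMSI/HMDS converts F1 into the thermodynamic bis(trimethylsilyl enol ether) F2.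
- MeLi (2 equiv) releases bis‑enolate 8 from F2, and 8 is allylated with 7 to give 9.

**Step 13 (deconjugative protonation).** The risks are γ‑protonation back to 19, C9 epimerisation, and base‑induced vinylogous retro‑aldol opening at the C1–C10 bond.
- The fallback sets out from 19 and comes back at 21.
- Soft enolisation with TMSOTf/Et3N gives the isolable tris(trimethylsilyl) dienol ether F5.
- TBAF/AcOH at −78 °C desilylates F5 under buffered conditions, α‑protonates at C9, and frees both hydroxyl groups in the same operation.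

## Further compounds

F1 | step 4 | trans‑fused saturated 4α‑methyl diketo ester | COC(=O)C1CC[C@H]2[C@H](C)C(=O)CC[C@]2(C)C1=O
F2 | step 4 | bis(trimethylsilyl enol ether) | COC(=O)C=1CC[C@H]2C(C)=C(O[Si](C)(C)C)CC[C@]2(C)C=1O[Si](C)(C)C
F3 | step 9 | mixed methyl oxalate of 13 | COC(=O)C=1CC[C@H]2[C@](C)(CC=C)[C@@H](OC(=O)C(=O)OC)C[C@H](B3OC(C)(C)C(C)(C)O3)[C@]2(C)C=1OS(=O)(=O)C(F)(F)F
F4 | step 9 | cesium oxalate of 13 | COC(=O)C=1CC[C@H]2[C@](C)(CC=C)[C@@H](OC(=O)C(=O)[O-])C[C@H](B3OC(C)(C)C(C)(C)O3)[C@]2(C)C=1OS(=O)(=O)C(F)(F)F.[Cs+]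
F5 | step 13 | tris(trimethylsilyl) dienol ether of 19 | COC(=O)C1=CC[C@H]2[C@](C)(C/C=C/C(C)(C)O[Si](C)(C)C)[C@@H](Cl)C[C@H](O[Si](C)(C)C)[C@]2(C)C1=CO[Si](C)(C)C
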